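**Retrosynthetic overview**
1. Target 14 ⇐ global O-debenzylation of 13; the (E)-stilbene C=C ⇐ Heck coupling of aryl bromide 10 with 3,5-diacetoxystyrene 11.
2. Key bond CH2–CH(Ar)2 ⇐ aldehyde 6 used as its N–H hydrazone 7, so the aldehyde carbon acts as a carbanion, adding to o-quinone methide 8 on a chiral Ru–bisphosphine catalyst. This sets the (S) centre, and N2 loss leaves the CH2 directly.
3. o-Quinone methide precursor, sulfone 5 ⇐ diol 4 ⇐ aryl Grignard 3 + 5-bromo-o-vanillin 2.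
4. No ring is constructed: all four benzene rings are bought. Only the dearomatised ring of 8 forms transiently and re-aromatises in the key step.

Assumption: the sense of induction of the chiral Ru catalyst cannot be predicted with certainty. The Me-BPE enantiomer giving the (S) product is chosen by trial.

**Step 1**
Reactants: 1 1-(benzyloxy)-4-bromo-2-methoxybenzene; 2 5-bromo-2-hydroxy-3-methoxybenzaldehyde
Product: 4 rac-4-bromo-2-{[4-(benzyloxy)-3-methoxyphenyl](hydroxy)methyl}-6-methoxyphenol, via aryl Grignard reagent 3 (not isolated)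
Conditions: 1, Mg, I2 (cat.), THF, reflux; then 2 (0.4 equiv), THF, 0 °C to rt; sat. aq NH4Cl
Reagents that add atoms: none
Why: Grignard 1,2-addition to a salicylaldehyde; the first equivalent deprotonates the phenol and the second adds to the chelated aldehyde. The carbinol centre is racemic and is erased later in 8.

**Step 2**
Reactants: 4 rac-4-bromo-2-{[4-(benzyloxy)-3-methoxyphenyl](hydroxy)methyl}-6-methoxyphenol
Product: 5 rac-4-bromo-2-{[4-(benzyloxy)-3-methoxyphenyl](4-methylbenzenesulfonyl)methyl}-6-methoxyphenol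
Conditions: p-TolSO2Na (1.5 equiv), HCO2H/H2O/THF, rt
Reagents that add atoms: sodium p-toluenesulfinate, Cc1ccc(cc1)S(=O)[O-].[Na+]
Why: acid-promoted SN1 substitution of the doubly activated benzhydrol by sulfinate (S-alkylation) gives the bench-stable 2-(aryl(sulfonyl)methyl)phenol, the standard base-triggered o-quinone methide precursor.

**Step 3 (key step)**
Reactants: 5 rac-sulfone; 6 2,4-bis(benzyloxy)benzaldehyde
Product: 10 2-{(1S)-2-[2,4-bis(benzyloxy)phenyl]-1-[4-(benzyloxy)-3-methoxyphenyl]ethyl}-4-bromo-6-methoxyphenol, via hydrazone 7 (not isolated), via o-quinone methide 8 (not isolated), via alkyldiazene 9 (not isolated)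
Conditions: 6 (1.5 equiv), N2H4·H2O (1.2 equiv per 6), THF, rt, volatiles removed in vacuo; then 5, [Ru(p-cymene)Cl2]2 (2.5 mol%), Me-BPE (6 mol%; the ligand antipode giving the (S) product), K3PO4 (2 equiv), THF, 35 °C
Reagents that add atoms: none
Why: Proposed new method: hydrazone 7 is the Ru(II)/phosphine "aldehyde as alkyl carbanion" nucleophile (carbonyl umpolung), whose closest known reactions are the racemic Ru/dmpe-catalysed 1,2- and 1,4-additions of N–H hydrazones to carbonyls and Michael acceptors, and asymmetric metal-catalysed 1,4-additions to o-quinone methides released from 2-(sulfonylmethyl)phenols; here K3PO4 releases 8 slowly from 5, the N-bound hydrazonide on the chiral Ru–Me-BPE centre delivers its azomethine carbon to the exocyclic carbon of the O-coordinated, s-cis-locked 8 through a closed cyclic transition state so that the ligand selects one face and sets the (S) centre, the ring re-aromatises, and diazene 9 loses N2 (Wolff–Kishner-type) to give the CH2; N-attack of 7 on 8 is reversible, so it only stores 8.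

**Step 4**
Reactants: 10 (S)-aryl bromide; 11 5-ethenyl-1,3-phenylene diacetate (3,5-diacetoxystyrene)
Product: 13 5-[(E)-2-(3-{(1S)-2-[2,4-bis(benzyloxy)phenyl]-1-[4-(benzyloxy)-3-methoxyphenyl]ethyl}-4-hydroxy-5-methoxyphenyl)ethenyl]benzene-1,3-diol, via stilbene diacetate 12 (not isolated)
Conditions: 11 (1.5 equiv), Pd2(dba)3 (2.5 mol%), [HP(t-Bu)3]BF4 (10 mol%), Cy2NMe (1.5 equiv), dioxane, 90 °C; then K2CO3, MeOH, rt (same pot)
Reagents that add atoms: none
Why: Mizoroki–Heck coupling with a bulky electron-rich phosphine suited to electron-rich aryl bromides; syn-insertion/syn-β-hydride elimination gives the (E)-stilbene. Carbonate-catalysed methanolysis then removes the two aryl acetates, and the non-acidic triarylethane centre is untouched.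

**Step 5**
Reactants: 13 tribenzyl ether
Product: 14 4-[(2S)-2-{5-[(E)-2-(3,5-dihydroxyphenyl)ethenyl]-2-hydroxy-3-methoxyphenyl}-2-(4-hydroxy-3-methoxyphenyl)ethyl]benzene-1,3-diol (CNP0254096.1)
Conditions: BCl3 (1 M in CH2Cl2, 8 equiv), C6HMe5 (10 equiv), CH2Cl2, −78 °C; MeOH/H2O quench
Reagents that add atoms: none
Why: Lewis-acid debenzylation of aryl benzyl ethers with pentamethylbenzene as a non-basic benzyl-cation scavenger. At −78 °C the two aryl methyl ethers and the stilbene are left intact, and the scavenger prevents C-benzylation of the electron-rich rings.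

**Compound list**
1 | 1-(benzyloxy)-4-bromo-2-methoxybenzene | COc1cc(Br)ccc1OCc1ccccc1 | starting material
2 | 5-bromo-2-hydroxy-3-methoxybenzaldehyde (5-bromo-o-vanillin) | COc1cc(Br)cc(C=O)c1O | starting material
3 | [4-(benzyloxy)-3-methoxyphenyl]magnesium bromide | COc1cc([Mg]Br)ccc1OCc1ccccc1 | intermediate
4 | rac-4-bromo-2-{[4-(benzyloxy)-3-methoxyphenyl](hydroxy)methyl}-6-methoxyphenol | COc1cc(C(O)c2cc(Br)cc(OC)c2O)ccc1OCc1ccccc1 | intermediate
5 | rac-4-bromo-2-{[4-(benzyloxy)-3-methoxyphenyl](4-methylbenzenesulfonyl)methyl}-6-methoxyphenol | COc1cc(C(c2cc(Br)cc(OC)c2O)S(=O)(=O)c2ccc(C)cc2)ccc1OCc1ccccc1 | intermediate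
6 | 2,4-bis(benzyloxy)benzaldehyde | O=Cc1ccc(OCc2ccccc2)cc1OCc1ccccc1 | starting material
7 | (E)-[2,4-bis(benzyloxy)benzylidene]hydrazine (N–H hydrazone of 6) | N/N=C/c1ccc(OCc2ccccc2)cc1OCc1ccccc1 | intermediate
8 | (6E)-6-[4-(benzyloxy)-3-methoxybenzylidene]-4-bromo-2-methoxycyclohexa-2,4-dien-1-one | O=C1C(OC)=CC(Br)=C/C1=C\c1ccc(OCc2ccccc2)c(OC)c1 | intermediate
9 | 2-{(1S)-2-[2,4-bis(benzyloxy)phenyl]-1-[4-(benzyloxy)-3-methoxyphenyl]-2-diazenylethyl}-4-bromo-6-methoxyphenol (C-2 configuration undefined) | COc1cc([C@H](C(N=N)c2ccc(OCc3ccccc3)cc2OCc2ccccc2)c2cc(Br)cc(OC)c2O)ccc1OCc1ccccc1 | intermediate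
10 | 2-{(1S)-2-[2,4-bis(benzyloxy)phenyl]-1-[4-(benzyloxy)-3-methoxyphenyl]ethyl}-4-bromo-6-methoxyphenol | COc1cc([C@H](Cc2ccc(OCc3ccccc3)cc2OCc2ccccc2)c2cc(Br)cc(OC)c2O)ccc1OCc1ccccc1 | intermediate
11 | 5-ethenyl-1,3-phenylene diacetate (3,5-diacetoxystyrene) | C=Cc1cc(OC(C)=O)cc(OC(C)=O)c1 | starting material
12 | 5-[(E)-2-(3-{(1S)-2-[2,4-bis(benzyloxy)phenyl]-1-[4-(benzyloxy)-3-methoxyphenyl]ethyl}-4-hydroxy-5-methoxyphenyl)ethenyl]-1,3-phenylene diacetate | COc1cc([C@H](Cc2ccc(OCc3ccccc3)cc2OCc2ccccc2)c2cc(/C=C/c3cc(OC(C)=O)cc(OC(C)=O)c3)cc(OC)c2O)ccc1OCc1ccccc1 | intermediate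
13 | 5-[(E)-2-(3-{(1S)-2-[2,4-bis(benzyloxy)phenyl]-1-[4-(benzyloxy)-3-methoxyphenyl]ethyl}-4-hydroxy-5-methoxyphenyl)ethenyl]benzene-1,3-diol | COc1cc([C@H](Cc2ccc(OCc3ccccc3)cc2OCc2ccccc2)c2cc(/C=C/c3cc(O)cc(O)c3)cc(OC)c2O)ccc1OCc1ccccc1 | intermediate
14 | 4-[(2S)-2-{5-[(E)-2-(3,5-dihydroxyphenyl)ethenyl]-2-hydroxy-3-methoxyphenyl}-2-(4-hydroxy-3-methoxyphenyl)ethyl]benzene-1,3-diol | COc1cc([C@H](Cc2ccc(O)cc2O)c2cc(/C=C/c3cc(O)cc(O)c3)cc(OC)c2O)ccc1O | target

**Totals**
Total step count: 5. Longest linear sequence: 5 steps (1/2 → 4 → 5 → 10 → 13 → 14).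

**Three steps most likely to fail**

Step 3 (asymmetric Ru hydrazone addition; the enantioselective form is unproven, and N-alkylation or catalyst binding by the phenoxide may interfere). The fallback sets out from 5 (with 6) and comes back at 10. Sulfone 5 is treated with Cs2CO3 in CH2Cl2 at 0 °C in the presence of aldehyde 6 and a chiral aminoindanol-derived triazolium carbene precatalyst. The Breslow intermediate of 6 (an acyl anion equivalent) adds 1,4 to 8 to give (2S)-1-[2,4-bis(benzyloxy)phenyl]-2-[4-(benzyloxy)-3-methoxyphenyl]-2-(5-bromo-2-hydroxy-3-methoxyphenyl)ethan-1-one F1. This is reduced at once under Luche conditions (NaBH4, CeCl3, MeOH, −40 °C) to limit enolisation, giving (2S)-1-[2,4-bis(benzyloxy)phenyl]-2-[4-(benzyloxy)-3-methoxyphenyl]-2-(5-bromo-2-hydroxy-3-methoxyphenyl)ethan-1-ol F2 as a carbinol epimer mixture. Ionic hydrogenation of the electron-rich benzylic carbinol (Et3SiH, BF3·OEt2, CH2Cl2, −78 °C) then gives 10.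

Step 4 (Heck coupling on an electron-rich bromophenol). The fallback sets out from 10 and comes back at 12. Suzuki–Miyaura vinylation of 10 with potassium vinyltrifluoroborate (PdCl2(dppf), Cs2CO3, THF/H2O, 80 °C) gives 2-{(1S)-2-[2,4-bis(benzyloxy)phenyl]-1-[4-(benzyloxy)-3-methoxyphenyl]ethyl}-4-ethenyl-6-methoxyphenol F3. Olefin cross-metathesis of this styrene with excess 11 (Hoveyda–Grubbs II, CH2Cl2, 40 °C) gives the (E)-stilbene diacetate 12, which is methanolysed to 13 as in step 4.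

Step 5 (BCl3 in the presence of the acid-sensitive p-hydroxystilbene). The fallback sets out from 10 and comes back at 14, changing the order so that the stilbene never meets the Lewis acid. Bromide 10 is debenzylated first (BCl3, C6HMe5, CH2Cl2, −78 °C) to 4-[(2S)-2-(5-bromo-2-hydroxy-3-methoxyphenyl)-2-(4-hydroxy-3-methoxyphenyl)ethyl]benzene-1,3-diol F4. Heck coupling of this with 11 (Pd2(dba)3, [HP(t-Bu)3]BF4, Cy2NMe, dioxane, 90 °C) gives 5-[(E)-2-{4-hydroxy-3-[(1S)-2-(2,4-dihydroxyphenyl)-1-(4-hydroxy-3-methoxyphenyl)ethyl]-5-methoxyphenyl}ethenyl]-1,3-phenylene diacetate F5. Degassed K2CO3/MeOH at rt in the same pot then gives 14.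

**Further compounds**
F1 | step 3 | (2S)-1-[2,4-bis(benzyloxy)phenyl]-2-[4-(benzyloxy)-3-methoxyphenyl]-2-(5-bromo-2-hydroxy-3-methoxyphenyl)ethan-1-one | COc1cc([C@H](C(=O)c2ccc(OCc3ccccc3)cc2OCc2ccccc2)c2cc(Br)cc(OC)c2O)ccc1OCc1ccccc1
F2 | step 3 | (2S)-1-[2,4-bis(benzyloxy)phenyl]-2-[4-(benzyloxy)-3-methoxyphenyl]-2-(5-bromo-2-hydroxy-3-methoxyphenyl)ethan-1-ol (C-1 epimer mixture) | COc1cc([C@H](C(O)c2ccc(OCc3ccccc3)cc2OCc2ccccc2)c2cc(Br)cc(OC)c2O)ccc1OCc1ccccc1
F3 | step 4 | 2-{(1S)-2-[2,4-bis(benzyloxy)phenyl]-1-[4-(benzyloxy)-3-methoxyphenyl]ethyl}-4-ethenyl-6-methoxyphenol | COc1cc([C@H](Cc2ccc(OCc3ccccc3)cc2OCc2ccccc2)c2cc(C=C)cc(OC)c2O)ccc1OCc1ccccc1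
F4 | step 5 | 4-[(2S)-2-(5-bromo-2-hydroxy-3-methoxyphenyl)-2-(4-hydroxy-3-methoxyphenyl)ethyl]benzene-1,3-diol | COc1cc([C@H](Cc2ccc(O)cc2O)c2cc(Br)cc(OC)c2O)ccc1O
F5 | step 5 | 5-[(E)-2-{4-hydroxy-3-[(1S)-2-(2,4-dihydroxyphenyl)-1-(4-hydroxy-3-methoxyphenyl)ethyl]-5-methoxyphenyl}ethenyl]-1,3-phenylene diacetate | COc1cc([C@H](Cc2ccc(O)cc2O)c2cc(/C=C/c3cc(OC(C)=O)cc(OC(C)=O)c3)cc(OC)c2O)ccc1O
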